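**Retrosynthetic overview**

- The strategy rests on the two oxygens of the end group sitting on tertiary carbons, C1 (exocyclic CMe2OH on C2) and C5 (ring C(CH3)OH), on either side of C6 in the cyclopentane ring C2–C6 (carotenoid locants, C7 on C6). Both are installed last by C–H oxidation of an all-cis hydrocarbon acid whose carboxyl carbon is C7.
- C7=C8 is disconnected by a Wittig reaction into a C10 lactol (C1–C7) and a C30 polyenyl phosphonium salt (C8–C1').
- The lactol comes from the cis-fused hydroxy γ-lactone, made in one operation from the all-cis acid by carboxylate-directed lactonisation at C1–H followed by hydroxylation at C5–H.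
- The acid comes from (S)-pulegone: Favorskii contraction forms the cyclopentane ring first, then kinetic protonation and hydrogenation set the all-cis triad. The lactone ring is closed second and opened again in the Wittig step.
- The C30 salt is assembled from pseudoionone (C15), 2,7-dimethylocta-2,4,6-trienedial (C10) and a C5 phosphonate.

Key step: step 5

Assumption: pseudoionone is used as the (3E,5E) isomer (isomer mixtures are fractionated before use).
Notation: locants C1–C15 and primed locants in the text are carotenoid locants of the target (C1 = isopropyl/CMe2O carbon, C2–C6 = ring, C5 = methyl-bearing ring carbon, C6 = ring carbon bearing C7). PDP = 1,1'-bis(pyridin-2-ylmethyl)-2,2'-bipyrrolidine, and its complex [Fe((S,S)-PDP)(MeCN)2](SbF6)2 contains divalent iron.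

**Route**

Step 1
Reactants: 1 (S)-(−)-pulegone
Product: 3 methyl (5S)-5-methyl-2-(propan-2-ylidene)cyclopentane-1-carboxylate (methyl pulegenate; epimer mixture at the ester-bearing carbon), via pulegone dibromide 2 (not isolated)
Conditions: Br2, NaHCO3, Et2O, −10 °C; then NaOMe, MeOH, reflux
Reagents that add atoms: sodium methoxide, [Na+].[O-]C
Why: Bromine adds across the enone double bond and the α,β-dibromo ketone undergoes Favorskii ring contraction (α'-enolate, cyclopropanone, methoxide opening with loss of the β-bromide), which leaves the C5 methyl stereocentre of pulegone untouched.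

Step 2
Reactants: 3 methyl pulegenate (epimer mixture)
Product: 5 methyl (1S,5S)-5-methyl-2-(propan-2-ylidene)cyclopentane-1-carboxylate (cis ester), via lithium dienolate 4 (not isolated)
Conditions: LiN(i-Pr)2, THF, −78 °C; then AcOH in THF, −78 °C
Reagents that add atoms: none
Why: Kinetic α-protonation of the ester dienolate at C6, on the face opposite the adjacent C5 methyl, should give the contra-thermodynamic cis ester from both epimers (deconjugative kinetic protonation of an extended enolate).

Step 3
Reactants: 5 cis ester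
Product: 6 methyl (1S,2S,5S)-5-methyl-2-(propan-2-yl)cyclopentane-1-carboxylate (all-cis ester)
Conditions: H2 (4 atm), PtO2, AcOH, rt
Reagents that add atoms: none
Why: Heterogeneous syn hydrogenation of the tetrasubstituted exocyclic alkene should occur on the face opposite the ester (held over the alkene by allylic 1,3-strain) and the C5 methyl, so the new C2 stereocentre carries isopropyl cis to both; any double-bond migration on the catalyst is reduced from the same face.

Step 4
Reactants: 6 all-cis ester
Product: 8 (1S,2S,5S)-5-methyl-2-(propan-2-yl)cyclopentane-1-carboxylic acid, via trimethylsilyl ester 7 (not isolated)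
Conditions: Me3SiI, CHCl3, 50 °C; then H2O
Reagents that add atoms: none
Why: Iodide attacks the O-methyl carbon of the silylated ester (SN2 ester dealkylation with iodotrimethylsilane) and water cleaves the silyl ester; this non-basic cleavage is chosen because hydroxide saponification of the hindered all-cis ester would risk epimerisation at C6.

Step 5
Reactants: 8 all-cis acid
Product: 10 (3aR,6R,6aR)-6-hydroxy-3,3,6-trimethylhexahydro-1H-cyclopenta[c]furan-1-one, via lactone 9 (not isolated)
Conditions: [Fe((S,S)-PDP)(MeCN)2](SbF6)2 (3 × 5 mol%), H2O2 (50% aq., 3 × 1.2 equiv), MeCN, rt; then AcOH (0.5 equiv), [Fe((S,S)-PDP)(MeCN)2](SbF6)2 (3 × 5 mol%), H2O2 (50% aq., 3 × 1.2 equiv), MeCN, rt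
Reagents that add atoms: hydrogen peroxide, OO
Why: Proposed new method: the carboxylate of 8 binds the iron centre in place of the usual acetic acid additive, the high-valent iron-oxo species (formally pentavalent iron) abstracts the γ-hydrogen of the cis isopropyl methine C1 through a cyclic transition state, and the tertiary radical is captured by rebound, either of the bound carboxylate or of hydroxyl followed by 5-exo-trig acyl substitution, so that the C1–O bond and γ-lactone 9 form with the cis ring fusion dictated by the cis C2/C6 substituents. Once the acid is consumed, added AcOH restores ordinary non-directed catalysis and a second oxo transfer hydroxylates C5–H; rebound outruns inversion of the tertiary radical, so OH takes the place of H with retention and the C5 configuration inherited from pulegone controls the new stereocentre. The closest known reactions are carboxylic-acid-directed γ-C–H lactonisation and tertiary C–H hydroxylation with iron PDP catalysts and H2O2, each established separately but not as one twofold operation on one substrate. In the first stage site selectivity rests on carboxylate direction, since C1–H is the only tertiary γ C–H, the β hydrogens would give a β-lactone and the ring γ methylenes a bridged lactone. In the second stage C6–H is α to the carbonyl and C2–H lies next to the acyloxy-bearing C1, so C5–H, exposed on the convex face and relieved of the cis interaction between its methyl and C7 on planarisation, is the least deactivated tertiary site; it is nevertheless β to the lactone carbonyl, so portionwise dosing is needed to hold back oxidation at the C3/C4 methylenes.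

Step 6
Reactants: 10 hydroxy lactone
Product: 11 (3aR,6R,6aR)-3,3,6-trimethylhexahydro-1H-cyclopenta[c]furan-1,6-diol (lactol; anomer mixture)
Conditions: i-Bu2AlH (2.2 equiv), CH2Cl2, −78 °C; aq. KNaC4H4O6 (potassium sodium tartrate)
Reagents that add atoms: none
Why: Partial reduction of the γ-lactone with i-Bu2AlH should stop at the tetrahedral aluminium hemiacetal at −78 °C (the first equivalent is consumed by the tertiary hydroxyl), and the ring stereocentres are not touched.

Step 7
Reactants: 12 (3E,5E)-pseudoionone
Product: 13 (4E,6E)-3,7,11-trimethyldodeca-1,4,6,10-tetraen-3-ol (racemic)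
Conditions: CH2=CHMgBr, THF, 0 °C; aq. NH4Cl
Reagents that add atoms: vinylmagnesium bromide, C=C[Mg]Br
Why: Grignard 1,2-addition to the dienone carbonyl gives the tertiary bis-allylic alcohol, whose carbinol stereocentre is racemic and is lost in the next step.

Step 8
Reactants: 13 vinyl carbinol
Product: 14 [(2E,4E,6E)-3,7,11-trimethyldodeca-2,4,6,10-tetraen-1-yl]triphenylphosphonium bromide (C15 salt)
Conditions: PPh3·HBr, MeOH, 0 °C to rt; crystallisation
Reagents that add atoms: triphenylphosphine hydrobromide, [PH+](c1ccccc1)(c1ccccc1)c1ccccc1.[Br-]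
Why: Acid ionises the tertiary alcohol to a delocalised allylic cation that triphenylphosphine captures at the unhindered primary terminus (SN1 substitution with allylic transposition), and the favoured 2E salt is purified by crystallisation.

Step 9
Reactants: 14 C15 salt; 15 (2E,4E,6E)-2,7-dimethylocta-2,4,6-trienedial
Product: 18 (2E,4E,6E,8E,10E,12E,14E)-2,7,11,15,19-pentamethylicosa-2,4,6,8,10,12,14,18-octaenal (C25 aldehyde), via C15 ylide 16 (not isolated), via 8Z aldehyde 17 (not isolated)
Conditions: 15 (3 equiv), NaOMe/MeOH added slowly, CH2Cl2, 0 °C; then I2 (cat.), CH2Cl2, rt, daylight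
Reagents that add atoms: none
Why: Wittig olefination of one formyl group, with the dialdehyde in excess to suppress the second condensation, forms C11'=C12', and iodine-catalysed equilibration converts the 8Z isomer into the all-E aldehyde.

Step 10
Reactants: 19 ethyl 2-(triphenylphosphoranylidene)propanoate; 20 chloroacetaldehyde
Product: 21 ethyl (2E)-4-chloro-2-methylbut-2-enoate
Conditions: 20 as 50% aq. solution, CH2Cl2, rt
Reagents that add atoms: none
Why: Wittig reaction of a stabilised ylide, which tolerates water and gives the E-trisubstituted enoate through reversible oxaphosphetane formation.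

Step 11
Reactants: 21 chloro ester
Product: 22 ethyl (2E)-4-(diethoxyphosphoryl)-2-methylbut-2-enoate
Conditions: P(OEt)3 (neat), 150 °C, EtCl distilled off
Reagents that add atoms: triethyl phosphite, CCOP(OCC)OCC
Why: Michaelis–Arbuzov reaction of the activated allylic chloride (SN2 attack by phosphorus, then dealkylation of the phosphonium ion by chloride) with the alkene geometry retained.

Step 12
Reactants: 18 C25 aldehyde; 22 C5 phosphonate
Product: 24 ethyl (2E,4E,6E,8E,10E,12E,14E,16E,18E)-2,6,11,15,19,23-hexamethyltetracosa-2,4,6,8,10,12,14,16,18,22-decaenoate (C30 ester), via sodium phosphonate anion 23 (not isolated)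
Conditions: NaH, THF, 0 °C; then 18, 0 °C to rt
Reagents that add atoms: none
Why: Horner–Wadsworth–Emmons reaction of the vinylogous phosphonate anion at the carbon next to phosphorus should form C11=C12 with E selectivity and keep the E geometry of C9=C10 set in 21.

Step 13
Reactants: 24 C30 ester
Product: 25 (2E,4E,6E,8E,10E,12E,14E,16E,18E)-2,6,11,15,19,23-hexamethyltetracosa-2,4,6,8,10,12,14,16,18,22-decaen-1-ol (C30 alcohol)
Conditions: i-Bu2AlH (2.5 equiv), CH2Cl2, −78 °C; aq. KNaC4H4O6 (potassium sodium tartrate)
Reagents that add atoms: none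
Why: 1,2-Reduction of the conjugated ester with i-Bu2AlH gives the primary allylic alcohol without touching the polyene.

Step 14
Reactants: 25 C30 alcohol
Product: 26 [(2E,4E,6E,8E,10E,12E,14E,16E,18E)-2,6,11,15,19,23-hexamethyltetracosa-2,4,6,8,10,12,14,16,18,22-decaen-1-yl]triphenylphosphonium bromide (C30 salt)
Conditions: PPh3·HBr, MeOH/CH2Cl2, 0 °C to rt, N2, dark
Reagents that add atoms: triphenylphosphine hydrobromide, [PH+](c1ccccc1)(c1ccccc1)c1ccccc1.[Br-]
Why: The polyenylic alcohol ionises readily and triphenylphosphine traps the delocalised cation at the primary terminus C8, the only position that keeps the full conjugation (SN1-type phosphonium salt formation as used for polyene Wittig salts).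

Step 15
Reactants: 11 lactol; 26 C30 salt
Product: 28 C40 diol as a 7E/7Z mixture (target constitution and ring configuration with undefined C7=C8 geometry), via C30 ylide 27 (not isolated)
Conditions: 1,2-epoxybutane (solvent), 65 °C, N2, dark
Reagents that add atoms: none
Why: Wittig olefination of the hydroxy aldehyde tautomer of the lactol, in which bromide opens the epoxide to an alkoxide that deprotonates the salt, so the ylide forms under nearly neutral conditions that should spare the β-hydroxy aldehyde from retro-aldol cleavage and C6 from epimerisation; the new C7=C8 bond forms as an E/Z mixture.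

Step 16
Reactants: 28 C40 diol (7E/7Z)
Product: 29 (all-E,2R,5R,6R)-2,6-cyclolycopene-1,5-diol (target)
Conditions: n-heptane, reflux, N2, dark; crystallisation
Reagents that add atoms: none
Why: Thermal Z to E isomerisation of the sterically hindered 7Z double bond should give the favoured all-E isomer, which is drawn out of the equilibrium by crystallisation.

**Compound list**

1 | (S)-(−)-pulegone, (5S)-5-methyl-2-(propan-2-ylidene)cyclohexan-1-one | C[C@H]1CCC(=C(C)C)C(=O)C1 | starting material
2 | pulegone dibromide, (5S)-2-bromo-2-(2-bromopropan-2-yl)-5-methylcyclohexan-1-one (epimers at the brominated ring carbon) | C[C@H]1CCC(Br)(C(C)(C)Br)C(=O)C1 | intermediate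
3 | methyl (5S)-5-methyl-2-(propan-2-ylidene)cyclopentane-1-carboxylate (epimer mixture at the ester-bearing carbon) | COC(=O)C1C(=C(C)C)CC[C@@H]1C | intermediate
4 | lithium methoxy[(2S)-2-methyl-5-(propan-2-ylidene)cyclopentylidene]methanolate (dienolate of 3) | COC([O-])=C1C(=C(C)C)CC[C@@H]1C.[Li+] | intermediate
5 | methyl (1S,5S)-5-methyl-2-(propan-2-ylidene)cyclopentane-1-carboxylate (cis) | COC(=O)[C@@H]1C(=C(C)C)CC[C@@H]1C | intermediate
6 | methyl (1S,2S,5S)-5-methyl-2-(propan-2-yl)cyclopentane-1-carboxylate (all-cis) | COC(=O)[C@@H]1[C@H](C(C)C)CC[C@@H]1C | intermediate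
7 | trimethylsilyl (1S,2S,5S)-5-methyl-2-(propan-2-yl)cyclopentane-1-carboxylate | C[Si](C)(C)OC(=O)[C@@H]1[C@H](C(C)C)CC[C@@H]1C | intermediate
8 | (1S,2S,5S)-5-methyl-2-(propan-2-yl)cyclopentane-1-carboxylic acid (all-cis) | OC(=O)[C@@H]1[C@H](C(C)C)CC[C@@H]1C | intermediate
9 | (3aR,6S,6aS)-3,3,6-trimethylhexahydro-1H-cyclopenta[c]furan-1-one | O=C1OC(C)(C)[C@@H]2CC[C@H](C)[C@H]12 | intermediate
10 | (3aR,6R,6aR)-6-hydroxy-3,3,6-trimethylhexahydro-1H-cyclopenta[c]furan-1-one | O=C1OC(C)(C)[C@@H]2CC[C@@](C)(O)[C@H]12 | intermediate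
11 | (3aR,6R,6aR)-3,3,6-trimethylhexahydro-1H-cyclopenta[c]furan-1,6-diol (anomer mixture) | OC1OC(C)(C)[C@@H]2CC[C@@](C)(O)[C@H]12 | intermediate
12 | (3E,5E)-6,10-dimethylundeca-3,5,9-trien-2-one (pseudoionone) | CC(C)=CCC/C(C)=C/C=C/C(C)=O | starting material
13 | (4E,6E)-3,7,11-trimethyldodeca-1,4,6,10-tetraen-3-ol (racemic) | CC(C)=CCC/C(C)=C/C=C/C(C)(O)C=C | intermediate
14 | [(2E,4E,6E)-3,7,11-trimethyldodeca-2,4,6,10-tetraen-1-yl]triphenylphosphonium bromide | CC(C)=CCC/C(C)=C/C=C/C(C)=C/C[P+](c1ccccc1)(c1ccccc1)c1ccccc1.[Br-] | intermediate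
15 | (2E,4E,6E)-2,7-dimethylocta-2,4,6-trienedial | O=C/C(C)=C/C=C/C=C(C)/C=O | starting material
16 | [(2E,4E,6E)-3,7,11-trimethyldodeca-2,4,6,10-tetraen-1-ylidene]triphenylphosphorane (C15 ylide) | CC(C)=CCC/C(C)=C/C=C/C(C)=C/C=P(c1ccccc1)(c1ccccc1)c1ccccc1 | intermediate
17 | (2E,4E,6E,8Z,10E,12E,14E)-2,7,11,15,19-pentamethylicosa-2,4,6,8,10,12,14,18-octaenal | CC(C)=CCC/C(C)=C/C=C/C(C)=C/C=C\C(C)=C\C=C\C=C(C)\C=O | intermediate
18 | (2E,4E,6E,8E,10E,12E,14E)-2,7,11,15,19-pentamethylicosa-2,4,6,8,10,12,14,18-octaenal (C25 aldehyde, C12–C1') | CC(C)=CCC/C(C)=C/C=C/C(C)=C/C=C/C(C)=C/C=C/C=C(C)/C=O | intermediate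
19 | ethyl 2-(triphenylphosphoranylidene)propanoate | CCOC(=O)C(C)=P(c1ccccc1)(c1ccccc1)c1ccccc1 | starting material
20 | chloroacetaldehyde | O=CCCl | starting material
21 | ethyl (2E)-4-chloro-2-methylbut-2-enoate | CCOC(=O)/C(C)=C/CCl | intermediate
22 | ethyl (2E)-4-(diethoxyphosphoryl)-2-methylbut-2-enoate | CCOC(=O)/C(C)=C/CP(=O)(OCC)OCC | intermediate
23 | sodium salt of 22 (phosphonate-stabilised allyl anion) | CCOC(=O)/C(C)=C/[CH-]P(=O)(OCC)OCC.[Na+] | intermediate
24 | ethyl (2E,4E,6E,8E,10E,12E,14E,16E,18E)-2,6,11,15,19,23-hexamethyltetracosa-2,4,6,8,10,12,14,16,18,22-decaenoate (C30 ester, C8–C1') | CC(C)=CCC/C(C)=C/C=C/C(C)=C/C=C/C(C)=C/C=C/C=C(C)/C=C/C=C(C)/C(=O)OCC | intermediate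
25 | (2E,4E,6E,8E,10E,12E,14E,16E,18E)-2,6,11,15,19,23-hexamethyltetracosa-2,4,6,8,10,12,14,16,18,22-decaen-1-ol | CC(C)=CCC/C(C)=C/C=C/C(C)=C/C=C/C(C)=C/C=C/C=C(C)/C=C/C=C(C)/CO | intermediate
26 | [(2E,4E,6E,8E,10E,12E,14E,16E,18E)-2,6,11,15,19,23-hexamethyltetracosa-2,4,6,8,10,12,14,16,18,22-decaen-1-yl]triphenylphosphonium bromide | CC(C)=CCC/C(C)=C/C=C/C(C)=C/C=C/C(C)=C/C=C/C=C(C)/C=C/C=C(C)/C[P+](c1ccccc1)(c1ccccc1)c1ccccc1.[Br-] | intermediate
27 | C30 ylide, the triphenylphosphorane derived from 26 by loss of HBr | CC(C)=CCC/C(C)=C/C=C/C(C)=C/C=C/C(C)=C/C=C/C=C(C)/C=C/C=C(C)/C=P(c1ccccc1)(c1ccccc1)c1ccccc1 | intermediate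
28 | C40 diol, 7E/7Z mixture, (1R,2R,3R) ring configuration as in 29 | CC(C)=CCC/C(C)=C/C=C/C(C)=C/C=C/C(C)=C/C=C/C=C(C)/C=C/C=C(C)/C=C[C@@H]1[C@H](C(C)(C)O)CC[C@@]1(C)O | intermediate
29 | (1R,2R,3R)-3-(2-hydroxypropan-2-yl)-1-methyl-2-[(1E,3E,5E,7E,9E,11E,13E,15E,17E,19E)-3,7,12,16,20,24-hexamethylpentacosa-1,3,5,7,9,11,13,15,17,19,23-undecaen-1-yl]cyclopentan-1-ol, (all-E,2R,5R,6R)-2,6-cyclolycopene-1,5-diol | CC(C)=CCC/C(C)=C/C=C/C(C)=C/C=C/C(C)=C/C=C/C=C(C)/C=C/C=C(C)/C=C/[C@@H]1[C@H](C(C)(C)O)CC[C@@]1(C)O | target

**Step count**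

Total: 16 steps. Longest linear sequence: 8 steps (steps 1–6, 15, 16; the polyene branch 7, 8, 9, 12, 13, 14, 15, 16 is equally long).

**Steps most likely to fail**

1. Step 5 (Proposed new method). The twofold oxidation may stall after the lactonisation: hydrogen abstraction at C5, which is β to the lactone carbonyl, may be too slow for the short-lived oxidant, so that catalyst decomposition and methylene oxidation at C3/C4 take over. A mismatched pairing of the chiral catalyst with the substrate could also slow the directed first stage. The fallback makes the two C–O bonds by known chemistry in separate operations and sets out from cis ester 5. Aqueous H2SO4 in AcOH protonates the isopropylidene group at C2, the tertiary C1 cation is trapped by the cis ester oxygen and methanol is lost, giving lactone 9 (acid-mediated lactonisation of a β,γ-unsaturated ester). Only the cis-fused ring can close, so C2 is fixed by the ring. Isolated 9 is then hydroxylated at C5–H with methyl(trifluoromethyl)dioxirane in CH2Cl2 at 0 °C (tertiary C–H hydroxylation with retention), which returns the route at hydroxy lactone 10.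

2. Step 15. The hindered lactol may open slowly and add the bulky C30 ylide slowly, while the transient β-hydroxy aldehyde undergoes retro-aldol ring opening or epimerisation at C6. The fallback extends the end group first with a small stabilised reagent and joins the chain at C11=C12 instead of C7=C8 (C15 + C25 in place of C10 + C30).
   - It sets out from lactol 11. Horner–Wadsworth–Emmons reaction with the anion of commercial ethyl (2E)-4-(diethoxyphosphoryl)-3-methylbut-2-enoate (LiN(SiMe3)2, THF, −78 °C) should give ethyl (2E,4E)-5-[(1R,2R,5R)-2-hydroxy-5-(2-hydroxypropan-2-yl)-2-methylcyclopentyl]-3-methylpenta-2,4-dienoate F1.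
   - i-Bu2AlH reduces it to the corresponding dienol F2, and MnO2 oxidises the primary allylic alcohol to the dienal F3.
   - In parallel, C25 aldehyde 18 is reduced with NaBH4 to the C25 alcohol F4 and converted with PPh3·HBr into the C25 phosphonium bromide F5.
   - Wittig coupling of F3 with the C25 ylide F6, generated from F5 in 1,2-epoxybutane, gives the C40 diol as an 11E/11Z mixture F7. The thermal equilibration and crystallisation of step 16 then return the route at target 29.

3. Step 3. Hydrogen uptake at the tetrasubstituted alkene may be incomplete, or delivery to the face opposite the ester may not be clean. The fallback inverts the order of control: C2 is set by chelation and C6 afterwards by kinetic protonation.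
   - It sets out from ester mixture 3. Equilibration with NaOMe in MeOH gives the trans ester, methyl (1R,5S)-5-methyl-2-(propan-2-ylidene)cyclopentane-1-carboxylate F8.
   - Hydrogenation with [Ir(cod)(PCy3)(py)]PF6 in CH2Cl2 is directed by the ester carbonyl to its own face and should give methyl (1R,2S,5S)-5-methyl-2-(propan-2-yl)cyclopentane-1-carboxylate F9, in which isopropyl and methyl are cis and the ester is trans to both.
   - Deprotonation with LiN(i-Pr)2 to the lithium enolate F10 and protonation with AcOH at −78 °C, from the face opposite both alkyl groups, returns the route at all-cis ester 6.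

**Further compounds**

F0 | step 5 | none | none
F1 | step 15 | ethyl (2E,4E)-5-[(1R,2R,5R)-2-hydroxy-5-(2-hydroxypropan-2-yl)-2-methylcyclopentyl]-3-methylpenta-2,4-dienoate | CCOC(=O)/C=C(C)/C=C/[C@@H]1[C@H](C(C)(C)O)CC[C@@]1(C)O
F2 | step 15 | (1R,2R,3R)-2-[(1E,3E)-5-hydroxy-3-methylpenta-1,3-dien-1-yl]-3-(2-hydroxypropan-2-yl)-1-methylcyclopentan-1-ol | OC/C=C(C)/C=C/[C@@H]1[C@H](C(C)(C)O)CC[C@@]1(C)O
F3 | step 15 | (2E,4E)-5-[(1R,2R,5R)-2-hydroxy-5-(2-hydroxypropan-2-yl)-2-methylcyclopentyl]-3-methylpenta-2,4-dienal | O=C/C=C(C)/C=C/[C@@H]1[C@H](C(C)(C)O)CC[C@@]1(C)O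
F4 | step 15 | (2E,4E,6E,8E,10E,12E,14E)-2,7,11,15,19-pentamethylicosa-2,4,6,8,10,12,14,18-octaen-1-ol | CC(C)=CCC/C(C)=C/C=C/C(C)=C/C=C/C(C)=C/C=C/C=C(C)/CO
F5 | step 15 | [(2E,4E,6E,8E,10E,12E,14E)-2,7,11,15,19-pentamethylicosa-2,4,6,8,10,12,14,18-octaen-1-yl]triphenylphosphonium bromide | CC(C)=CCC/C(C)=C/C=C/C(C)=C/C=C/C(C)=C/C=C/C=C(C)/C[P+](c1ccccc1)(c1ccccc1)c1ccccc1.[Br-]
F6 | step 15 | C25 ylide, the triphenylphosphorane derived from F5 by loss of HBr | CC(C)=CCC/C(C)=C/C=C/C(C)=C/C=C/C(C)=C/C=C/C=C(C)/C=P(c1ccccc1)(c1ccccc1)c1ccccc1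
F7 | step 15 | C40 diol as an 11E/11Z mixture, otherwise as 29 | CC(C)=CCC/C(C)=C/C=C/C(C)=C/C=C/C(C)=C/C=C/C=C(\C)C=C/C=C(C)/C=C/[C@@H]1[C@H](C(C)(C)O)CC[C@@]1(C)O
F8 | step 3 | methyl (1R,5S)-5-methyl-2-(propan-2-ylidene)cyclopentane-1-carboxylate (trans) | COC(=O)[C@H]1C(=C(C)C)CC[C@@H]1C
F9 | step 3 | methyl (1R,2S,5S)-5-methyl-2-(propan-2-yl)cyclopentane-1-carboxylate | COC(=O)[C@H]1[C@H](C(C)C)CC[C@@H]1C
F10 | step 3 | lithium methoxy[(2S,5S)-2-methyl-5-(propan-2-yl)cyclopentylidene]methanolate (enolate of F9) | COC([O-])=C1[C@H](C(C)C)CC[C@@H]1C.[Li+]
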